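At early times the starting material has two ways out, and the choice for the next run hangs on how it divides between them.

    starting material ⇌ target + released group (K1 = 0.0011 M, k1 = 0.30 /s)
    target ⇌ isomer of the product (K2 = 0.52, k2 = 0.083 /s)
    starting material + protic impurity → quenched substrate (k3 = 170 /M/s)
    target → over-reaction product (k4 = 0.95 /s)

| flask | starting material | protic impurity | time |
|---|---|---|---|
| south-east | 2.0 mM | 1.00 mM | 5.0 s |
| north-west | 2.0 mM | 1.00 mM | 8.0 s |
| north-east | 2.0 mM | 1.00 mM | 12 s |

1. which of these there is most of at the end, counted by the starting material in it, south-east (isomer of the product / target / starting material / over-reaction product)
2. which of these there is most of at the end, counted by the starting material in it, north-west (isomer of the product / target / starting material / over-reaction product)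
3. which of these there is most of at the end, counted by the starting material in it, north-east (isomer of the product / target / starting material / over-reaction product)
4. the largest of these amounts at the end, in percent of the starting material charged, south-east
5. the largest of these amounts at the end, in percent of the starting material charged, north-west
6. the largest of these amounts at the end, in percent of the starting material charged, north-east

In the north-east flask the first step starts 1.8 times as fast as the quench, forward rate alone, and this ratio of the two rates is the selectivity factor. Both rates carry the starting material as a factor, so it cancels from their ratio, and with the impurity as charged the ratio gives 63.8%. This is the branching share: the first step's rate constant over the sum of that constant and the quench constant times the impurity present. The target then goes on to over-reaction product faster than to its isomer, with 0.95 /s against 0.083 /s, so the share serves as a first estimate of the over-reaction product.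

The correction concerns the impurity. At that share the quench is reckoned to take 0.723 mM from a charge of 1.00 mM, so the impurity falls during the run. Taking it midway, at 0.638 mM, raises the share to 73.4%, which is larger. This reckoning by hand, with the way back not counted, therefore puts the final over-reaction product between these two shares.

The time can stay as it is. The first step, by its forward rate only, has a half-life of 2.3 s, and the north-east reading at 12 s lies 5.22 such half-lives out. The starting material charge can stay too, since it does not appear in the share. The next run therefore keeps both and changes the impurity charge.

The forecast names over-reaction product as the largest in south-east, north-west and north-east, at 47.5%, 58% and 63.7%. Its ground is that the target “stays near a lagged steady state”.

over-reaction product leads in south-east, north-west and north-east, at 47.7%, 58.3% and 64.2%, inside the forecast's ranges. In the north-east flask, 2.81% of the starting material still stands at 12 s. Read at 50 s, that flask keeps 38% of its impurity charge. The impurity midway between charge and remainder is therefore 0.688 mM, which gives a branching share of 72.0%, and the over-reaction product in that flask stands at 68.8%.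

Its constants are those of an exercise; the run is a simulation.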